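## Analysis of the target

Compound 31 is a 1,7,8,8a-tetrahydro-6H-isochromen-6-one. Ring A is a 2H-pyran (O2, C1, C3, C4, C4a, C8a), fused through C4a–C8a to ring B, a cyclohexenone (C4a, C5, C6, C7, C8, C8a). The unit O2–C3=C4–C4a=C5–C6=O is a doubly vinylogous ester that runs on into C1'=C2' of the (E)-heptenyl side chain at C3. Six stereocentres fall into two sets. On ring B, C7 (S, tertiary carbinol with methyl), C8 (R) and C8a (S) carry the C7 hydroxyl trans to the C8 hydroxyl and the C8 hydroxyl cis to the C8a–C1 bond. In the side chain, C3' (R, tertiary allylic carbinol), C4' (S) and C5' (R) are separated from the ring set by five sp2 carbons, so each set needs its own source of chirality. Sensitive points are the tertiary α-ketol at C6/C7 (ketol shift), the C3' hydroxyl, which is allylic and conjugated with O2 and so ionises easily in acid, the electron-rich trienyl ether, and the γ-hydrogen at C8a, which a base can remove with loss of the C1 or C8 oxygen. The hard part is the array C6(=O)–C7(OH)(CH3)–C8(OH): C7 bears no hydrogen, and C6 and C7 are both carbonyl-derived carbons of like polarity. The plan rests on this feature. The C6–C7 bond of ring B belongs to an acyloin with a fully substituted carbinol carbon, so it is made by adding a C6 acyl anion equivalent to a C7 methyl ketone.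

## Retrosynthetic reasoning

**O2–C3 (31 to 30).** Ring A is opened at the enol ether bond, giving the enynone pentaol 30 with a free C1 hydroxyl and a C3≡C4 triple bond. C3 is the δ-carbon of the ynenone, so a 6-endo addition of O2 is favoured by both ring size and polarity. Cutting here leaves the acid-sensitive trienyl ether to be formed last, under neutral catalysis by a cationic monovalent gold complex.

**Silyl groups and C4a=C5 (30 to 29 to 28).** All hydroxyls of 30 are silylated in 29, and global desilylation is placed before ring A closure because 29 tolerates buffered fluoride better than 31 would. The C4a=C5 bond of 29 is traced to β-elimination of a C4a silyloxy group from the ring B ketol 28. Holding C4a as a saturated, silylated tertiary carbinol keeps enal, enone and 1,3-dicarbonyl reactivity out of the ring-forming step and makes the C4a configuration irrelevant.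

**C6–C7 (28 to 27).** Ring B is cut between the ketone carbon and the tertiary carbinol carbon. This is the only ring B bond whose two ends are both carbonyl carbons in the open form, and the only cut that leaves C8 and C8a as an acyclic pair. The forward step joins the C6 aldehyde of 27 to its C7 methyl ketone by polarity reversal and sets C7.

**Timing of the two carbonyl groups (27 to 26 to 25 to 24).** A free methyl ketone at C7 cannot be present while an acetylide and an ester enolate are added at C4a. An aldehyde at C6 cannot be made by hydride reduction beside that ketone. C7 is therefore carried as an N,N-dimethylamide and C6 as a methyl ester. The ester of 24 is reduced first to alcohol 25 (the amide is inert). The amide is then turned into the ketone of 26 by a methyl organolithium. Only then is the primary alcohol oxidised to the aldehyde of 27.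

**C4a–C5 (24 and 23 to 20 plus 21).** The two-carbon arm is removed as the enolate of methyl acetate 21 adding to the C4a ketone of ynone 20. An ynone is a reactive, unhindered acceptor, and the epimeric mixture at C4a needs no control.

**C4–C4a (20 to 18 plus 10).** The ynone is cut at the acyl–alkyne bond into diamide 18, whose C4a carbonyl is an N-methoxy-N-methylamide, and the side-chain enyne 10. This is the point of convergence: five of the six stereocentres exist before it, and a lithium acetylide does not attack the dimethylamide at C7.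

**C8a–C1 and the malate core (18 to 17 to 16 to 15 to 11 plus 12).** C8 and C8a are the carbinol and α-carbon of dimethyl (R)-malate 11. Anti hydroxymethylation of its dianion with formaldehyde 12 sets C8a. The new hydroxyl closes onto the C7 ester to give lactone 15, which distinguishes C7 (lactone) from C4a (methyl ester) at no extra cost. Aminolysis of the lactone gives 16, silylation gives 17, and ester-to-amide exchange gives 18.

**Side chain (10 to 8 to 5 plus 6, 5 to 1).** The enyne is taken back to diynol 8, whose proximal triple bond is reduced to the E alkene under direction by the tertiary hydroxyl. The C3'–C2' bond is cut to methyl ketone 5 and the diyne 6, with the α-silyloxy centre controlling C3'. Ketone 5 comes from L-allo-isoleucine 1, which already holds C4' and C5'.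

## Alternatives that were turned down

**Alternative 1:** domino Knoevenagel and hetero-Diels–Alder reaction.
- Disconnection: C4=C4a, C4a–C8a and O2–C1, so both rings are made together.
- Forward key step: a C4a aldehyde condenses with the side-chain β-keto allyl ester. The resulting 1-oxadiene (O2=C3–C4=C4a) adds across a C8a=C1 vinyl group to give the trans-fused pyranocyclohexane A1.
- For it: three bonds, two rings and the side-chain union in one metal-free operation. In bonds and rings per step it is clearly stronger than the chosen plan.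
- Against it: the tether forces the electrophilic carbon C4a onto the substituted alkene carbon C8a and the oxygen onto the terminal CH2. Charge would then build on a primary carbon, and the dienophile is an unactivated monosubstituted alkene, so forcing conditions are likely and the tertiary allylic alcohol would not survive them. A1 is also at the wrong oxidation level: C4a is an sp3 stereocentre that must be erased, C6 is a protected alcohol, and C4 carries an ester. Deallylation and decarboxylation, acetonide removal, oxidation at C6 and dehydrogenation across C4a–C5 would all follow on a sensitive dienyl ether. The C6/C7/C8 triad must still be built beforehand on an open chain.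
- Comparison: the chosen plan makes one ring bond in its key step, but at the final oxidation level, and reaches C4a=C5 by a simple elimination.

**Alternative 2:** ring opening of a donor–acceptor cyclobutanone.
- Disconnection: C4a–C8a and C7–C8, a formal [4+2] assembly of ring B.
- Forward key step: EtAlCl2 opens a 3-ethoxycyclobutanone between C7 and C4a. An enol ether carbon (C8a, inside a 1,3-dioxine) attacks the C4a oxocarbenium ion, the C7 enolate closes on C8, and ethanol is lost to give ynenone A2.
- For it: two C–C bonds, the enone already in place, a cis-fused dioxane that fixes the C8/C8a relation, and a short end-game. On convergence and on bonds per step it is stronger than the benzoin plan.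
- Against it: the cyclobutanone needs two fully substituted carbons (C4a with ethoxy and enynyl, C7 with methyl and silyloxy), and its synthesis as one regio- and stereoisomer is a project of its own. On ring opening C7 becomes a planar enolate, so its configuration must be set anew in the closure onto C8 with no obvious control element. The C4a cation is propargylic and ambident. EtAlCl2 is harsh towards the tertiary allylic silyl ether.
- Comparison: the chosen plan takes C8 and C8a from malate with certainty and leaves only C7 to a chair transition state.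

**Alternative 3:** gold cascade on an acyclic diynone.
- Disconnection: O2–C3 and C4a=C5, with the C6 oxygen coming from water.
- Forward key step: Ph3PAuNTf2 in wet solvent is asked to do three things. The C1 hydroxyl adds 6-endo to the ynone, an ethynyl carbinol at C7 is hydrated to the C6 methyl ketone, and that methyl ketone condenses with the C4a carbonyl to give A3.
- For it: A3 is two silyl groups away from the target, all stereocentres are set on an open chain, and C7 arises from a simple acetylide addition. In step count it beats the chosen plan, which needs four operations for the same bonds.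
- Against it: once O2 has added, the C4a carbonyl is a vinylogous ester carbonyl and a poor aldol acceptor. A tertiary ethynyl carbinol under cationic gold and water can also undergo Meyer–Schuster rearrangement. Two alkynes must react in different modes in one flask.
- Comparison: the chosen plan gives each event its own reagent and precedent (carbene for C6–C7, base for C4a=C5, gold for O2–C3), so a failure can be located and repaired.

Key step: step 17

## Route

Remark: locants C1 to C8a are those of the isochromenone core of 31 and C1' to C7' those of its side chain, and they are kept for all intermediates. C4a is formed as a mixture of two epimers in step 12 and becomes sp2 in step 18, so it is left open in names (RS) and SMILES.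

Step 1
Reactants: 1 L-allo-isoleucine
Product: 2 (2S,3R)-2-hydroxy-3-methylpentanoic acid
Conditions: NaNO2, 1 M H2SO4 (aq), 0 °C to rt
Reagents that add atoms: water, O
Why: Diazotisation of an α-amino acid goes with net retention through the α-lactone (double inversion), so C4' is kept and C5' is untouched.

Step 2
Reactants: 2 (2S,3R)-2-hydroxy-3-methylpentanoic acid
Product: 3 (2S,3R)-2-hydroxy-N-methoxy-N,3-dimethylpentanamide
Conditions: MeNH(OMe)·HCl, EDC·HCl, HOBt, N-methylmorpholine, CH2Cl2, 0 °C to rt
Reagents that add atoms: N,O-dimethylhydroxylamine hydrochloride, CNOC.Cl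
Why: Carbodiimide amide coupling; the N-methoxy-N-methylamide is chosen because it stops at the ketone stage in step 4.

Step 3
Reactants: 3 hydroxy amide
Product: 4 (2S,3R)-2-[(tert-butyldimethylsilyl)oxy]-N-methoxy-N,3-dimethylpentanamide
Conditions: TBSCl, imidazole, DMF, rt
Reagents that add atoms: tert-butyldimethylsilyl chloride, CC(C)(C)[Si](C)(C)Cl
Why: Standard silylation of a secondary alcohol; the bulky, non-chelating silyl ether is the control element for step 5.

Step 4
Reactants: 4 silyloxy amide
Product: 5 (3S,4R)-3-[(tert-butyldimethylsilyl)oxy]-4-methylhexan-2-one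
Conditions: MeMgBr, THF, 0 °C; NH4Cl (aq)
Reagents that add atoms: methylmagnesium bromide, C[Mg]Br
Why: Weinreb ketone synthesis; the chelated tetrahedral intermediate prevents a second addition, and the α-silyloxy centre is not expected to epimerise at 0 °C.

Step 5
Reactants: 5 methyl ketone; 6 1,4-bis(trimethylsilyl)buta-1,3-diyne
Product: 8 (5R,6S,7R)-6-[(tert-butyldimethylsilyl)oxy]-5,7-dimethyl-1-(trimethylsilyl)nona-1,3-diyn-5-ol, via lithium 4-(trimethylsilyl)buta-1,3-diyn-1-ide 7 (not isolated)
Conditions: 6, MeLi·LiBr, THF, 0 °C to rt; then 5, −78 °C; NH4Cl (aq)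
Reagents that add atoms: none
Why: MeLi removes one silyl group of 6, and the diynide 7 adds to the ketone under Felkin–Anh (polar) control. The C4' silyloxy group lies anti to the incoming nucleophile, which passes the hydrogen and gives the (3'R) tertiary carbinol; chelation is not expected for a silyl ether with a lithium reagent in THF.

Step 6
Reactants: 8 diynol
Product: 10 (3E,5R,6S,7R)-6-[(tert-butyldimethylsilyl)oxy]-5,7-dimethylnon-3-en-1-yn-5-ol, via the 1-trimethylsilyl enynol 9 (not isolated)
Conditions: NaAlH2(OCH2CH2OMe)2, THF, 0 °C to rt; then MeOH, K2CO3, rt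
Reagents that add atoms: none
Why: Hydroxyl-directed trans-hydroalumination of a propargylic alcohol reduces only the proximal triple bond and gives the E alkene; methoxide in methanol then cleaves the alkynylsilane.

Step 7
Reactants: 11 dimethyl (R)-malate; 12 formaldehyde
Product: 15 methyl (3S,4R)-4-hydroxy-5-oxooxolane-3-carboxylate, via dilithium dianion of dimethyl (R)-malate 13 (not isolated), via dimethyl (2R,3S)-2-hydroxy-3-(hydroxymethyl)butanedioate 14 (not isolated)
Conditions: LiN(iPr)2 (2.2 equiv), THF, −78 to −20 °C; monomeric CH2O in THF, −78 °C; 1 M HCl; then p-TsOH (cat.), CH2Cl2, rt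
Reagents that add atoms: none
Why: Fráter–Seebach reaction: the chelated dianion 13 is attacked by formaldehyde anti to the alkoxide, which sets C8a relative to C8. The new primary hydroxyl then closes onto the adjacent α-hydroxy ester carbonyl to give the trans γ-lactone, so C7 (lactone) and C4a (methyl ester) are differentiated.

Step 8
Reactants: 15 hydroxy lactone
Product: 16 methyl (2S,3R)-4-(dimethylamino)-3-hydroxy-2-(hydroxymethyl)-4-oxobutanoate
Conditions: Me2NH (2 M in THF), 0 °C to rt
Reagents that add atoms: dimethylamine, CNC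
Why: Aminolysis of a lactone; the α-hydroxy γ-lactone is far more electrophilic than the α-branched methyl ester, so only the lactone should open. This fixes C7 as a dimethylamide (a masked methyl ketone inert to acetylides, ester enolates and LiBH4) and frees the C1 hydroxyl.

Step 9
Reactants: 16 diol
Product: 17 methyl (2S,3R)-4-(dimethylamino)-4-oxo-3-[(triethylsilyl)oxy]-2-{[(triethylsilyl)oxy]methyl}butanoate
Conditions: TESCl (2.4 equiv), imidazole, DMAP (cat.), CH2Cl2, 0 °C to rt
Reagents that add atoms: triethylsilyl chloride, CC[Si](Cl)(CC)CC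
Why: Routine silylation of a primary and a secondary alcohol; no differentiation is needed because both ethers are removed together in step 19.

Step 10
Reactants: 17 ester amide
Product: 18 (2S,3R)-N1-methoxy-N1,N4,N4-trimethyl-3-[(triethylsilyl)oxy]-2-{[(triethylsilyl)oxy]methyl}butanediamide
Conditions: MeNH(OMe)·HCl, AlMe3, CH2Cl2, 0 to 40 °C; KNaC4H4O6 (aq)
Reagents that add atoms: N,O-dimethylhydroxylamine hydrochloride, CNOC.Cl
Why: Weinreb aminolysis of the methyl ester with the aluminium amide; the tertiary amide at C7 does not react, and the non-basic reagent avoids β-elimination of the silyloxy groups at C8a.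

Step 11
Reactants: 18 diamide; 10 side-chain enyne
Product: 20 (2R,3S,7E,9R,10S,11R)-10-[(tert-butyldimethylsilyl)oxy]-9-hydroxy-N,N,9,11-tetramethyl-4-oxo-2-[(triethylsilyl)oxy]-3-{[(triethylsilyl)oxy]methyl}tridec-7-en-5-ynamide, via dilithium salt of the side-chain enyne 19 (not isolated)
Conditions: 10 (1.3 equiv), n-BuLi (2.6 equiv), THF, −78 °C; then 18, −78 to −40 °C; NH4Cl (aq) at −78 °C
Reagents that add atoms: none
Why: Acyl substitution of an N-methoxy-N-methylamide by a lithium acetylide through the chelated tetrahedral intermediate, so there is no over-addition. A plain N,N-dimethylamide is not attacked by a lithium acetylide at low temperature, and the alkoxide of 19 is a spectator; the cold quench keeps the liberated amine from adding to the ynone.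

Step 12
Reactants: 20 ynone; 21 methyl acetate
Product: 23 methyl (3RS,6E,8R,9S,10R)-9-[(tert-butyldimethylsilyl)oxy]-3-{(2S,3R)-4-(dimethylamino)-4-oxo-1,3-bis[(triethylsilyl)oxy]butan-2-yl}-3,8-dihydroxy-8,10-dimethyldodec-6-en-4-ynoate, via lithium enolate of methyl acetate 22 (not isolated)
Conditions: LiN(iPr)2, 21, THF, −78 °C (4 equiv of 22); then 20, −78 °C; NH4Cl (aq) at −78 °C
Reagents that add atoms: none
Why: Acetate aldol addition; a lithium ester enolate adds 1,2 to an ynone at −78 °C, and one equivalent is used up by the C3' hydroxyl. No control at C4a is needed because this centre becomes sp2 in step 18.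

Step 13
Reactants: 23 diol ester
Product: 24 methyl (3RS,6E,8R,9S,10R)-9-[(tert-butyldimethylsilyl)oxy]-3-{(2S,3R)-4-(dimethylamino)-4-oxo-1,3-bis[(triethylsilyl)oxy]butan-2-yl}-8,10-dimethyl-3,8-bis[(triethylsilyl)oxy]dodec-6-en-4-ynoate
Conditions: TESOTf (3 equiv), 2,6-lutidine, CH2Cl2, −78 to 0 °C
Reagents that add atoms: triethylsilyl trifluoromethanesulfonate, CC[Si](CC)(CC)OS(=O)(=O)C(F)(F)F
Why: A silyl triflate silylates both tertiary alcohols; the C4a ether blocks retro-aldol and hemiketal formation and later serves as the leaving group.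

Step 14
Reactants: 24 ester
Product: 25 (2R,3S,4RS,7E,9R,10S,11R)-10-[(tert-butyldimethylsilyl)oxy]-4-(2-hydroxyethyl)-N,N,9,11-tetramethyl-2,4,9-tris[(triethylsilyl)oxy]-3-{[(triethylsilyl)oxy]methyl}tridec-7-en-5-ynamide
Conditions: LiBH4, THF, 0 °C to rt
Reagents that add atoms: none
Why: LiBH4 reduces esters but leaves tertiary amides, alkynes and silyl ethers alone, so C6 reaches the alcohol level while C7 stays masked.

Step 15
Reactants: 25 hydroxy amide
Product: 26 (3R,4S,5RS,8E,10R,11S,12R)-11-[(tert-butyldimethylsilyl)oxy]-5-(2-hydroxyethyl)-10,12-dimethyl-3,5,10-tris[(triethylsilyl)oxy]-4-{[(triethylsilyl)oxy]methyl}tetradec-8-en-6-yn-2-one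
Conditions: MeLi (3 equiv), THF, −78 °C; NH4Cl (aq) at −78 °C
Reagents that add atoms: methyllithium, [Li]C
Why: Addition of an organolithium to a tertiary amide gives a stable lithium hemiaminal that releases the ketone only on work-up. The first equivalent is consumed by the hydroxyl, and the low temperature should suppress silyl migration and epimerisation at C8.

Step 16
Reactants: 26 hydroxy ketone
Product: 27 (3RS,6E,8R,9S,10R)-9-[(tert-butyldimethylsilyl)oxy]-8,10-dimethyl-3-{(2S,3R)-4-oxo-1,3-bis[(triethylsilyl)oxy]pentan-2-yl}-3,8-bis[(triethylsilyl)oxy]dodec-6-en-4-ynal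
Conditions: Dess–Martin periodinane, NaHCO3, CH2Cl2, 0 °C to rt
Reagents that add atoms: none
Why: Dess–Martin oxidation of the primary alcohol under buffered, non-basic conditions; the ketone, silyl ethers and enyne are inert, and the β-silyloxy aldehyde is never exposed to base.

Step 17
Reactants: 27 keto aldehyde
Product: 28 (2S,3R,4S,5RS)-5-{(3E,5R,6S,7R)-6-[(tert-butyldimethylsilyl)oxy]-5,7-dimethyl-5-[(triethylsilyl)oxy]non-3-en-1-yn-1-yl}-2-hydroxy-2-methyl-3,5-bis[(triethylsilyl)oxy]-4-{[(triethylsilyl)oxy]methyl}cyclohexan-1-one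
Conditions: (5aS,10bR)-2-(pentafluorophenyl)-5a,10b-dihydro-4H,6H-indeno[2,1-b][1,2,4]triazolo[4,3-d][1,4]oxazin-2-ium tetrafluoroborate (20 mol %), Et3N (20 mol %), toluene (0.02 M), rt
Reagents that add atoms: none
Why: Et3N deprotonates the triazolium salt, the carbene adds to the unhindered C6 aldehyde, and proton transfer gives the Breslow enaminol, an acyl anion equivalent. This nucleophile attacks the C7 ketone in a 6-exo-trig closure that forms C6–C7 and ring B; release of the carbene leaves the C6 ketone and the C7 tertiary alcohol. The closest known reaction type is the carbene-catalysed intramolecular crossed aldehyde–ketone benzoin reaction that gives six-membered tertiary α-ketols. Cross-selectivity is built in, because only the aldehyde can become the acyl anion and the ketone can only accept; dilution suppresses intermolecular benzoin reaction. C7 is set by the substrate in a chair-like transition state: the C8a silyloxymethyl group is equatorial, the C8 silyloxy group axial, and the ketone oxygen axial and anti to the C8–O dipole with the methyl equatorial, which places the C7 hydroxyl trans to the C8 oxygen (7S). The chiral triazolium is meant to reinforce this facial preference. The weak base and the saturated, silylated C4a keep enal formation by β-elimination slow, and both C4a epimers should converge on the same C7, C8, C8a triad.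

Step 18
Reactants: 28 ring B ketol
Product: 29 (4S,5R,6S)-3-{(3E,5R,6S,7R)-6-[(tert-butyldimethylsilyl)oxy]-5,7-dimethyl-5-[(triethylsilyl)oxy]non-3-en-1-yn-1-yl}-6-hydroxy-6-methyl-5-[(triethylsilyl)oxy]-4-{[(triethylsilyl)oxy]methyl}cyclohex-2-en-1-one
Conditions: DBU, CH2Cl2, 0 °C to rt
Reagents that add atoms: none
Why: E1cB elimination; the ketone can enolise only towards C5 (C7 is quaternary), and the enolate expels the C4a silyloxide to give the enone conjugated with the enyne. A short reaction time at low temperature should limit vinylogous deprotonation at C8a.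

Step 19
Reactants: 29 silylated enynone
Product: 30 (4S,5R,6S)-3-[(3E,5R,6S,7R)-5,6-dihydroxy-5,7-dimethylnon-3-en-1-yn-1-yl]-5,6-dihydroxy-4-(hydroxymethyl)-6-methylcyclohex-2-en-1-one
Conditions: HF·pyridine, pyridine, THF, 0 °C to rt
Reagents that add atoms: none
Why: Fluoride cleavage of all five silyl ethers, buffered with pyridine; it is placed before ring A closure because the electron-poor enynone should tolerate it better than the trienyl ether of 31.

Step 20
Reactants: 30 enynone pentaol
Product: 31 (7S,8R,8aS)-3-[(1E,3R,4S,5R)-3,4-dihydroxy-3,5-dimethylhept-1-en-1-yl]-7,8-dihydroxy-7-methyl-1,7,8,8a-tetrahydro-6H-isochromen-6-one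
Conditions: Ph3PAuNTf2 (5 mol %), THF/CH2Cl2, rt
Reagents that add atoms: none
Why: Gold-catalysed 6-endo-dig hydroalkoxylation; the C1 hydroxyl attacks C3, the δ-carbon of the ynenone, which is favoured by both polarity (1,6-addition) and ring size, and protodeauration at C4 gives the isochromenone. The C8 and C7 hydroxyls cannot reach the alkyne without forming a bridgehead alkene, and the side-chain hydroxyls are held away by the E double bond.

## Compound list

1 | L-allo-isoleucine | CC[C@@H](C)[C@H](N)C(=O)O | starting material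
2 | (2S,3R)-2-hydroxy-3-methylpentanoic acid | CC[C@@H](C)[C@H](O)C(=O)O | intermediate
3 | (2S,3R)-2-hydroxy-N-methoxy-N,3-dimethylpentanamide | CC[C@@H](C)[C@H](O)C(=O)N(C)OC | intermediate
4 | (2S,3R)-2-[(tert-butyldimethylsilyl)oxy]-N-methoxy-N,3-dimethylpentanamide | CC[C@@H](C)[C@H](O[Si](C)(C)C(C)(C)C)C(=O)N(C)OC | intermediate
5 | (3S,4R)-3-[(tert-butyldimethylsilyl)oxy]-4-methylhexan-2-one | CC[C@@H](C)[C@H](O[Si](C)(C)C(C)(C)C)C(C)=O | intermediate
6 | 1,4-bis(trimethylsilyl)buta-1,3-diyne | C[Si](C)(C)C#CC#C[Si](C)(C)C | starting material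
7 | lithium 4-(trimethylsilyl)buta-1,3-diyn-1-ide (not isolated) | [Li]C#CC#C[Si](C)(C)C | intermediate
8 | (5R,6S,7R)-6-[(tert-butyldimethylsilyl)oxy]-5,7-dimethyl-1-(trimethylsilyl)nona-1,3-diyn-5-ol | CC[C@@H](C)[C@H](O[Si](C)(C)C(C)(C)C)[C@](C)(O)C#CC#C[Si](C)(C)C | intermediate
9 | (3E,5R,6S,7R)-6-[(tert-butyldimethylsilyl)oxy]-5,7-dimethyl-1-(trimethylsilyl)non-3-en-1-yn-5-ol (not isolated) | CC[C@@H](C)[C@H](O[Si](C)(C)C(C)(C)C)[C@](C)(O)/C=C/C#C[Si](C)(C)C | intermediate
10 | (3E,5R,6S,7R)-6-[(tert-butyldimethylsilyl)oxy]-5,7-dimethylnon-3-en-1-yn-5-ol (side-chain enyne) | CC[C@@H](C)[C@H](O[Si](C)(C)C(C)(C)C)[C@](C)(O)/C=C/C#C | intermediate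
11 | dimethyl (R)-malate | COC(=O)C[C@@H](O)C(=O)OC | starting material
12 | formaldehyde | C=O | starting material
13 | dilithium dianion of dimethyl (R)-malate (not isolated) | COC(=O)[C@H](O[Li])C=C(O[Li])OC | intermediate
14 | dimethyl (2R,3S)-2-hydroxy-3-(hydroxymethyl)butanedioate (not isolated) | COC(=O)[C@@H](CO)[C@@H](O)C(=O)OC | intermediate
15 | methyl (3S,4R)-4-hydroxy-5-oxooxolane-3-carboxylate | COC(=O)[C@H]1COC(=O)[C@@H]1O | intermediate
16 | methyl (2S,3R)-4-(dimethylamino)-3-hydroxy-2-(hydroxymethyl)-4-oxobutanoate | COC(=O)[C@@H](CO)[C@@H](O)C(=O)N(C)C | intermediate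
17 | methyl (2S,3R)-4-(dimethylamino)-4-oxo-3-[(triethylsilyl)oxy]-2-{[(triethylsilyl)oxy]methyl}butanoate | COC(=O)[C@@H](CO[Si](CC)(CC)CC)[C@@H](O[Si](CC)(CC)CC)C(=O)N(C)C | intermediate
18 | (2S,3R)-N1-methoxy-N1,N4,N4-trimethyl-3-[(triethylsilyl)oxy]-2-{[(triethylsilyl)oxy]methyl}butanediamide | CON(C)C(=O)[C@@H](CO[Si](CC)(CC)CC)[C@@H](O[Si](CC)(CC)CC)C(=O)N(C)C | intermediate
19 | dilithium salt (C3' alkoxide, C4 acetylide) of enyne 10 (not isolated) | CC[C@@H](C)[C@H](O[Si](C)(C)C(C)(C)C)[C@](C)(O[Li])/C=C/C#C[Li] | intermediate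
20 | (2R,3S,7E,9R,10S,11R)-10-[(tert-butyldimethylsilyl)oxy]-9-hydroxy-N,N,9,11-tetramethyl-4-oxo-2-[(triethylsilyl)oxy]-3-{[(triethylsilyl)oxy]methyl}tridec-7-en-5-ynamide (ynone) | CC[C@@H](C)[C@H](O[Si](C)(C)C(C)(C)C)[C@](C)(O)/C=C/C#CC(=O)[C@@H](CO[Si](CC)(CC)CC)[C@@H](O[Si](CC)(CC)CC)C(=O)N(C)C | intermediate
21 | methyl acetate | CC(=O)OC | starting material
22 | lithium enolate of methyl acetate (not isolated) | C=C(O[Li])OC | intermediate
23 | methyl (3RS,6E,8R,9S,10R)-9-[(tert-butyldimethylsilyl)oxy]-3-{(2S,3R)-4-(dimethylamino)-4-oxo-1,3-bis[(triethylsilyl)oxy]butan-2-yl}-3,8-dihydroxy-8,10-dimethyldodec-6-en-4-ynoate | CC[C@@H](C)[C@H](O[Si](C)(C)C(C)(C)C)[C@](C)(O)/C=C/C#CC(O)(CC(=O)OC)[C@@H](CO[Si](CC)(CC)CC)[C@@H](O[Si](CC)(CC)CC)C(=O)N(C)C | intermediate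
24 | methyl (3RS,6E,8R,9S,10R)-9-[(tert-butyldimethylsilyl)oxy]-3-{(2S,3R)-4-(dimethylamino)-4-oxo-1,3-bis[(triethylsilyl)oxy]butan-2-yl}-8,10-dimethyl-3,8-bis[(triethylsilyl)oxy]dodec-6-en-4-ynoate | CC[C@@H](C)[C@H](O[Si](C)(C)C(C)(C)C)[C@](C)(O[Si](CC)(CC)CC)/C=C/C#CC(O[Si](CC)(CC)CC)(CC(=O)OC)[C@@H](CO[Si](CC)(CC)CC)[C@@H](O[Si](CC)(CC)CC)C(=O)N(C)C | intermediate
25 | (2R,3S,4RS,7E,9R,10S,11R)-10-[(tert-butyldimethylsilyl)oxy]-4-(2-hydroxyethyl)-N,N,9,11-tetramethyl-2,4,9-tris[(triethylsilyl)oxy]-3-{[(triethylsilyl)oxy]methyl}tridec-7-en-5-ynamide | CC[C@@H](C)[C@H](O[Si](C)(C)C(C)(C)C)[C@](C)(O[Si](CC)(CC)CC)/C=C/C#CC(O[Si](CC)(CC)CC)(CCO)[C@@H](CO[Si](CC)(CC)CC)[C@@H](O[Si](CC)(CC)CC)C(=O)N(C)C | intermediate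
26 | (3R,4S,5RS,8E,10R,11S,12R)-11-[(tert-butyldimethylsilyl)oxy]-5-(2-hydroxyethyl)-10,12-dimethyl-3,5,10-tris[(triethylsilyl)oxy]-4-{[(triethylsilyl)oxy]methyl}tetradec-8-en-6-yn-2-one | CC[C@@H](C)[C@H](O[Si](C)(C)C(C)(C)C)[C@](C)(O[Si](CC)(CC)CC)/C=C/C#CC(O[Si](CC)(CC)CC)(CCO)[C@@H](CO[Si](CC)(CC)CC)[C@@H](O[Si](CC)(CC)CC)C(C)=O | intermediate
27 | (3RS,6E,8R,9S,10R)-9-[(tert-butyldimethylsilyl)oxy]-8,10-dimethyl-3-{(2S,3R)-4-oxo-1,3-bis[(triethylsilyl)oxy]pentan-2-yl}-3,8-bis[(triethylsilyl)oxy]dodec-6-en-4-ynal (keto aldehyde, key-step precursor) | CC[C@@H](C)[C@H](O[Si](C)(C)C(C)(C)C)[C@](C)(O[Si](CC)(CC)CC)/C=C/C#CC(O[Si](CC)(CC)CC)(CC=O)[C@@H](CO[Si](CC)(CC)CC)[C@@H](O[Si](CC)(CC)CC)C(C)=O | intermediate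
28 | (2S,3R,4S,5RS)-5-{(3E,5R,6S,7R)-6-[(tert-butyldimethylsilyl)oxy]-5,7-dimethyl-5-[(triethylsilyl)oxy]non-3-en-1-yn-1-yl}-2-hydroxy-2-methyl-3,5-bis[(triethylsilyl)oxy]-4-{[(triethylsilyl)oxy]methyl}cyclohexan-1-one (ring B acyloin, key-step product) | CC[C@@H](C)[C@H](O[Si](C)(C)C(C)(C)C)[C@](C)(O[Si](CC)(CC)CC)/C=C/C#CC1(O[Si](CC)(CC)CC)CC(=O)[C@@](C)(O)[C@H](O[Si](CC)(CC)CC)[C@@H]1CO[Si](CC)(CC)CC | intermediate
29 | (4S,5R,6S)-3-{(3E,5R,6S,7R)-6-[(tert-butyldimethylsilyl)oxy]-5,7-dimethyl-5-[(triethylsilyl)oxy]non-3-en-1-yn-1-yl}-6-hydroxy-6-methyl-5-[(triethylsilyl)oxy]-4-{[(triethylsilyl)oxy]methyl}cyclohex-2-en-1-one | CC[C@@H](C)[C@H](O[Si](C)(C)C(C)(C)C)[C@](C)(O[Si](CC)(CC)CC)/C=C/C#CC1=CC(=O)[C@@](C)(O)[C@H](O[Si](CC)(CC)CC)[C@@H]1CO[Si](CC)(CC)CC | intermediate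
30 | (4S,5R,6S)-3-[(3E,5R,6S,7R)-5,6-dihydroxy-5,7-dimethylnon-3-en-1-yn-1-yl]-5,6-dihydroxy-4-(hydroxymethyl)-6-methylcyclohex-2-en-1-one | CC[C@@H](C)[C@H](O)[C@](C)(O)/C=C/C#CC1=CC(=O)[C@@](C)(O)[C@H](O)[C@@H]1CO | intermediate
31 | (7S,8R,8aS)-3-[(1E,3R,4S,5R)-3,4-dihydroxy-3,5-dimethylhept-1-en-1-yl]-7,8-dihydroxy-7-methyl-1,7,8,8a-tetrahydro-6H-isochromen-6-one | CC[C@@H](C)[C@H](O)[C@](C)(O)/C=C/C1=CC2=CC(=O)[C@@](C)(O)[C@H](O)[C@@H]2CO1 | target

## Step count and least certain steps

Total step count: 20 (6 for the side-chain enyne 10, 4 for diamide 18, 10 from the union to 31).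
Longest linear sequence: 16 steps (steps 1 to 6, then 11 to 20, from L-allo-isoleucine 1); the sequence from dimethyl (R)-malate 11 is 14 steps.

**Step 17 (key step).** Three things may go wrong. Base-induced β-elimination of the C4a silyloxy group may turn the aldehyde into an enal before the carbene engages it. The two C4a epimers may cyclise at different rates. The facial preference of the substrate and that of the catalyst may oppose each other and give poor selectivity at C7. If pairing with the antipodal triazolium salt does not cure this, the fallback leaves carbene catalysis. Keto aldehyde 27 is treated with SmI2 in THF with t-BuOH at −78 °C, so that the aldehyde ketyl adds to the C7 ketone in a pinacol-type cyclisation. This gives the ring B C6,C7-diol F1, with the new C7 hydroxyl expected anti to the C8 silyloxy group. Parikh–Doering oxidation (SO3·pyridine, DMSO, iPr2NEt) of the secondary C6 alcohol then returns to 28.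

**Step 12.** The basic lithium enolate may deprotonate C8a of the ynone instead of adding, leading to epimerisation or loss of a β-silyloxy group, or it may add in conjugate fashion. The fallback replaces the lithium enolate by a neutral zinc enolate: a Reformatsky reaction of 20 with methyl bromoacetate and activated zinc in THF, which adds to enolisable ketones and returns directly to 23.

**Step 11 (with step 10).** Amide exchange on the hindered ester may be sluggish, and the acetylide may fail to distinguish cleanly between the two amides. The fallback sets out from ester 17. LiBH4 reduction gives the primary alcohol F2, Dess–Martin oxidation gives aldehyde F3, and addition of the dilithium salt 19 gives the propargylic alcohol F4 (an aldehyde reacts far faster than any amide). Oxidation with MnO2 returns to ynone 20.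

**Step 15.** The lithium alkoxide at C6 may take over the silyl group from the C4a oxygen, or the amide may react slowly enough for enolisation at C8 to compete. The fallback sets out from 25. The primary hydroxyl is capped (TMSCl, Et3N) as the trimethylsilyl ether F5. MeLi then gives the methyl ketone F6 with no alkoxide present. Citric acid in MeOH removes the primary trimethylsilyl group and returns to 26.

**Step 5.** Felkin–Anh control by the silyloxy group may give poor facial selectivity at C3'. The fallback uses chelation control with the roles of the two carbon groups exchanged. From hydroxy amide 3, 4-methoxybenzyl trichloroacetimidate with acid catalysis gives the 4-methoxybenzyl ether F7. Diynide 7 converts it into diynone F8. MeMgBr in Et2O or CH2Cl2 at −78 °C adds through the five-membered magnesium chelate, past the C4' hydrogen, to give the (3'R) tertiary alcohol F9. DDQ gives diol F10, and TBSOTf with 2,6-lutidine at −78 °C silylates only the secondary hydroxyl, which returns to 8.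

**Step 20.** On the unprotected pentaol, 5-exo attack at C4 may compete, or traces of acid may ionise the C3' alcohol of the product. The fallback closes ring A with the other hydroxyls still silylated. From 29, PPTS in MeOH at 0 °C removes the primary triethylsilyl group to give the C1 alcohol F11. Ph3PAuNTf2 closes ring A to the silylated isochromenone F12. HF·pyridine buffered with pyridine then returns to 31.

## Further compounds

F1 | step 17 | ring B C6,C7-diol, the C6 alcohol corresponding to ketone 28 (C6 and C4a left open) | CC[C@@H](C)[C@H](O[Si](C)(C)C(C)(C)C)[C@](C)(O[Si](CC)(CC)CC)/C=C/C#CC1(O[Si](CC)(CC)CC)CC(O)[C@@](C)(O)[C@H](O[Si](CC)(CC)CC)[C@@H]1CO[Si](CC)(CC)CC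
F0 | step 12 | none | none
F2 | step 11 | (2R,3S)-4-hydroxy-N,N-dimethyl-2-[(triethylsilyl)oxy]-3-{[(triethylsilyl)oxy]methyl}butanamide | OC[C@@H](CO[Si](CC)(CC)CC)[C@@H](O[Si](CC)(CC)CC)C(=O)N(C)C
F3 | step 11 | (2R,3S)-N,N-dimethyl-4-oxo-2-[(triethylsilyl)oxy]-3-{[(triethylsilyl)oxy]methyl}butanamide | O=C[C@@H](CO[Si](CC)(CC)CC)[C@@H](O[Si](CC)(CC)CC)C(=O)N(C)C
F4 | step 11 | propargylic alcohol, the C4a carbinol (both epimers) corresponding to ynone 20 | CC[C@@H](C)[C@H](O[Si](C)(C)C(C)(C)C)[C@](C)(O)/C=C/C#CC(O)[C@@H](CO[Si](CC)(CC)CC)[C@@H](O[Si](CC)(CC)CC)C(=O)N(C)C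
F5 | step 15 | C6 trimethylsilyl ether of hydroxy amide 25 | CC[C@@H](C)[C@H](O[Si](C)(C)C(C)(C)C)[C@](C)(O[Si](CC)(CC)CC)/C=C/C#CC(O[Si](CC)(CC)CC)(CCO[Si](C)(C)C)[C@@H](CO[Si](CC)(CC)CC)[C@@H](O[Si](CC)(CC)CC)C(=O)N(C)C
F6 | step 15 | C6 trimethylsilyl ether of hydroxy ketone 26 | CC[C@@H](C)[C@H](O[Si](C)(C)C(C)(C)C)[C@](C)(O[Si](CC)(CC)CC)/C=C/C#CC(O[Si](CC)(CC)CC)(CCO[Si](C)(C)C)[C@@H](CO[Si](CC)(CC)CC)[C@@H](O[Si](CC)(CC)CC)C(C)=O
F7 | step 5 | (2S,3R)-N-methoxy-2-[(4-methoxybenzyl)oxy]-N,3-dimethylpentanamide | CC[C@@H](C)[C@H](OCc1ccc(OC)cc1)C(=O)N(C)OC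
F8 | step 5 | (6S,7R)-6-[(4-methoxybenzyl)oxy]-7-methyl-1-(trimethylsilyl)nona-1,3-diyn-5-one | CC[C@@H](C)[C@H](OCc1ccc(OC)cc1)C(=O)C#CC#C[Si](C)(C)C
F9 | step 5 | (5R,6S,7R)-6-[(4-methoxybenzyl)oxy]-5,7-dimethyl-1-(trimethylsilyl)nona-1,3-diyn-5-ol | CC[C@@H](C)[C@H](OCc1ccc(OC)cc1)[C@](C)(O)C#CC#C[Si](C)(C)C
F10 | step 5 | (5R,6S,7R)-5,7-dimethyl-1-(trimethylsilyl)nona-1,3-diyne-5,6-diol | CC[C@@H](C)[C@H](O)[C@](C)(O)C#CC#C[Si](C)(C)C
F11 | step 20 | C1 alcohol of enynone 29 (C8 and C3' triethylsilyl and C4' tert-butyldimethylsilyl ethers kept) | CC[C@@H](C)[C@H](O[Si](C)(C)C(C)(C)C)[C@](C)(O[Si](CC)(CC)CC)/C=C/C#CC1=CC(=O)[C@@](C)(O)[C@H](O[Si](CC)(CC)CC)[C@@H]1CO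
F12 | step 20 | 8,3'-bis(triethylsilyl) 4'-(tert-butyldimethylsilyl) ether of target 31 | CC[C@@H](C)[C@H](O[Si](C)(C)C(C)(C)C)[C@](C)(O[Si](CC)(CC)CC)/C=C/C1=CC2=CC(=O)[C@@](C)(O)[C@H](O[Si](CC)(CC)CC)[C@@H]2CO1
A1 | alternative 1 | trans-fused pyranocyclohexane with C4 allyl ester, C6/C7 acetonide and C8 silyl ether | CC[C@@H](C)[C@H](O[Si](C)(C)C(C)(C)C)[C@](C)(O)/C=C/C1=C(C(=O)OCC=C)[C@H]2C[C@H]3OC(C)(C)O[C@@]3(C)[C@H](O[Si](C)(C)C(C)(C)C)[C@@H]2CO1
A2 | alternative 2 | ring B ynenone cis-fused to a 2-tert-butyl-1,3-dioxane | CC[C@@H](C)[C@H](O[Si](C)(C)C(C)(C)C)[C@](C)(O[Si](CC)(CC)CC)/C=C/C#CC1=CC(=O)[C@@](C)(O[Si](CC)(CC)CC)[C@@H]2O[C@@H](C(C)(C)C)OC[C@H]12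
A3 | alternative 3 | 8,4'-bis(tert-butyldimethylsilyl) ether of target 31 | CC[C@@H](C)[C@H](O[Si](C)(C)C(C)(C)C)[C@](C)(O)/C=C/C1=CC2=CC(=O)[C@@](C)(O)[C@H](O[Si](C)(C)C(C)(C)C)[C@@H]2CO1
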